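**Retrosynthetic overview**

1. The target is a benzene ring (ring A, C4a–C8a) fused to a hydroxylated pyran (ring B, O1–C2–C3–C4) and linked through C6–CH2 to a 4-hydroxy-2-pyrone (ring C). The last disconnection is the methylene bridge, made by Mannich / ortho-quinone methide coupling of acylphloroglucinol chromanol 19 with pyrone 24.
2. The C8 acyl group comes from a C8 bromide by Br–Li exchange and Weinreb acylation with the amide of (S)-2-methylbutanoic acid. The C3 carbinol comes from asymmetric epoxidation of a C3=C4 chromene and hydride opening at C4.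
3. Ring B is built on ring A in the key step: an aryne across C4a≡C8a takes up 3-methylbut-2-enal, forming O1–C8a and C4–C4a in a formal [2+2]; 4π ring opening and oxa-6π closure (O1–C2) then give the 2H-chromene.
4. Enabling feature: the ring-fusion atoms C4a and C8a are neighbours in ring A and C4a is flanked by the C5 oxygen, which polarises the aryne so that oxygen goes to C8a and carbon to C4a. The O1–C2(Me)2–C3–C4 unit of ring B is the O=C–C=C(Me)2 skeleton of the enal, with no stereocentre at C2.
5. Order of ring formation: ring A is bought, ring B is closed in step 3, ring C is made separately (steps 10 and 11) and attached in step 12.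

Key step: step 3

Remark on the chemistry: benzyl ethers are used on O5 and O7 because they tolerate fluoride, hydride and organolithium reagents and leave by neutral hydrogenolysis, which does not endanger the ketone α-stereocentre; compounds 1, 6, 14, 20 and 21 are taken as commercial.

**Route**

Step 1
Reactants: 1 3,5-bis(benzyloxy)phenol
Product: 2 3,5-bis(benzyloxy)-2-bromophenol
Conditions: NBS (1.0 equiv), iPr2NH (10 mol%), CH2Cl2, −78 to 0 °C
Reagents that add atoms: N-bromosuccinimide, O=C1CCC(=O)N1Br
Why: Amine-mediated ortho-selective electrophilic bromination of a phenol, in which the N-bromoamine is delivered through hydrogen bonding to the phenolic OH, so that bromine should enter C2 and not the more hindered C4 between the two benzyloxy groups.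

Step 2
Reactants: 2 3,5-bis(benzyloxy)-2-bromophenol
Product: 5 3,5-bis(benzyloxy)-2-(trimethylsilyl)phenyl trifluoromethanesulfonate, via aryl trimethylsilyl ether 3 (not isolated), via lithium 2-silylphenoxide 4 (not isolated)
Conditions: HMDS, THF, 65 °C, then evaporation; n-BuLi (1.1 equiv), THF, −78 to 25 °C; Tf2O (1.2 equiv), −78 °C
Reagents that add atoms: hexamethyldisilazane, C[Si](C)(C)N[Si](C)(C)C; trifluoromethanesulfonic anhydride, O=S(=O)(OS(=O)(=O)C(F)(F)F)C(F)(F)F
Why: Standard three-stage preparation of an ortho-silylaryl triflate (O-silylation, bromine–lithium exchange with anionic 1,3-O-to-C silyl shift, i.e. retro-Brook rearrangement, then O-triflation), the exchange at −78 °C being faster than deprotonation of the benzyl ethers.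

Step 3
Reactants: 5 3,5-bis(benzyloxy)-2-(trimethylsilyl)phenyl trifluoromethanesulfonate; 6 3-methylbut-2-enal
Product: 10 5,7-bis(benzyloxy)-2,2-dimethyl-2H-chromene, via aryne 7 (not isolated), via benzoxete 8 (not isolated), via ortho-quinone methide 9 (not isolated)
Conditions: CsF (3 equiv), 6 (5 equiv), MeCN, 25 to 50 °C, 5 added slowly
Reagents that add atoms: none
Why: Fluoride attacks silicon of 5 and triflate leaves to give the aryne 7 across C4a≡C8a; the benzyloxy group on C5, directly flanking C4a, distorts and polarises the triple bond so that the carbonyl oxygen of 6 bonds to the remote carbon C8a while the developing carbanion at C4a, stabilised inductively by the C5 oxygen, bonds to the aldehyde carbon (O1–C8a and C4–C4a formed in an asynchronous formal [2+2] cycloaddition, benzoxete 8). Strain-driven 4π-electrocyclic ring opening of 8 gives the ortho-quinone methide 9, and a thermally allowed disrotatory oxa-6π electrocyclisation closes the pyran ring (ring B) through O1–C2 and restores the aromaticity of ring A. The closest known reaction type is the aryne–carbonyl [2+2]/ring-opening cascade of fluoride-generated arynes with α,β-unsaturated aldehydes to 2H-chromenes and with formamides to salicylaldehyde derivatives. No stereocentre survives the step, because C2 carries two methyl groups and the stereocentre of 8 is erased on ring opening. The step needs regioselectivity (oxygen on C8a, carbon on C4a), which the C5 alkoxy group secures as in nucleophilic additions to 3-alkoxyarynes in general, and chemoselectivity for the C=O group over ene reaction or [2+2] addition at the C=C bond of 6, which the strongly polarised aryne, the excess of 6 and the slow release of the aryne should favour.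

Step 4
Reactants: 10 5,7-bis(benzyloxy)-2,2-dimethyl-2H-chromene
Product: 11 (3S,4S)-5,7-bis(benzyloxy)-3,4-epoxy-2,2-dimethylchromane
Conditions: (S,S)-(salen)MnCl, i.e. chloro[(S,S)-N,N′-bis(3,5-di-tert-butylsalicylidene)cyclohexane-1,2-diaminato]manganese, a trivalent manganese complex (5 mol%), NMO (5 equiv), mCPBA (2 equiv), CH2Cl2, −78 °C; cold aq. NaOH; product used crude
Reagents that add atoms: 3-chloroperbenzoic acid, O=C(OO)c1cccc(Cl)c1
Why: Jacobsen–Katsuki asymmetric epoxidation, for which cis-configured 2,2-dimethyl-2H-chromenes are the best substrate class; the (S,S)-salen ligand should direct oxygen transfer to the face of C3=C4 that gives the (3S,4S)-epoxide, and the low-temperature peracid/N-oxide variant avoids chlorination of the electron-rich arene and acid-induced opening of the labile benzylic epoxide.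

Step 5
Reactants: 11 (3S,4S)-5,7-bis(benzyloxy)-3,4-epoxy-2,2-dimethylchromane
Product: 12 (3S)-5,7-bis(benzyloxy)-2,2-dimethylchroman-3-ol
Conditions: LiAlH4 (1.5 equiv), THF, −20 to 0 °C; then H2O, aq. NaOH
Reagents that add atoms: none
Why: Regioselective SN2 hydride opening of an epoxide, in which hydride attacks the benzylic and less hindered C4 (C3 is neopentyl-like, next to the fully substituted C2), so that the C3–O bond and the (S) configuration set in step 4 are retained.

Step 6
Reactants: 12 (3S)-5,7-bis(benzyloxy)-2,2-dimethylchroman-3-ol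
Product: 13 (3S)-5,7-bis(benzyloxy)-8-bromo-2,2-dimethylchroman-3-ol
Conditions: NBS (1.0 equiv), CH2Cl2, −78 to −40 °C
Reagents that add atoms: N-bromosuccinimide, O=C1CCC(=O)N1Br
Why: Electrophilic aromatic bromination, expected at C8 (flanked by the ring oxygen O1 and one benzyloxy group) and not at C6 (flanked by two benzyloxy groups), the same C8 preference that N-bromosuccinimide shows with 5,7-di-O-benzylflavan-3-ols; the site is to be confirmed by HMBC and NOE before going on.

Step 7
Reactants: 14 (S)-2-methylbutanoic acid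
Product: 16 (S)-N-methoxy-N,2-dimethylbutanamide, via acyl imidazolide 15 (not isolated)
Conditions: 1,1′-carbonyldiimidazole (1.1 equiv), CH2Cl2, 25 °C; then MeNHOMe·HCl (1.2 equiv), 25 °C
Reagents that add atoms: N,O-dimethylhydroxylamine hydrochloride, CNOC.Cl
Why: Weinreb amide formation through the acyl imidazolide, a near-neutral amidation that does not touch the α-stereocentre taken from 14.

Step 8
Reactants: 13 (3S)-5,7-bis(benzyloxy)-8-bromo-2,2-dimethylchroman-3-ol; 16 (S)-N-methoxy-N,2-dimethylbutanamide
Product: 18 (2S)-1-[(3S)-5,7-bis(benzyloxy)-3-hydroxy-2,2-dimethylchroman-8-yl]-2-methylbutan-1-one, via C8-lithiated lithium alkoxide 17 (not isolated)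
Conditions: n-BuLi (2.1 equiv), THF, −78 °C; then 16 (1.5 equiv), −78 to −20 °C; aq. NH4Cl
Reagents that add atoms: none
Why: Bromine–lithium exchange (the first equivalent of n-BuLi deprotonates the C3 hydroxyl) followed by Weinreb ketone synthesis, which stops at the ketone stage and frees the ketone only on work-up, so that the (S)-α-stereocentre is never exposed to base as an enolisable ketone.

Step 9
Reactants: 18 (2S)-1-[(3S)-5,7-bis(benzyloxy)-3-hydroxy-2,2-dimethylchroman-8-yl]-2-methylbutan-1-one
Product: 19 (2S)-2-methyl-1-[(3S)-3,5,7-trihydroxy-2,2-dimethylchroman-8-yl]butan-1-one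
Conditions: H2 (1 atm), Pd/C (10%), EtOAc, 25 °C
Reagents that add atoms: none
Why: Hydrogenolysis of benzyl aryl ethers over palladium on carbon under neutral conditions, which should leave the hindered, hydrogen-bonded aryl ketone and both stereocentres untouched.

Step 10
Reactants: 20 ethyl 3-oxopentanoate; 21 N-methoxy-N-methylpropanamide
Product: 23 ethyl 4-methyl-3,5-dioxoheptanoate, via dilithium dienolate 22 (not isolated)
Conditions: LiN(iPr)2 (2.2 equiv), THF, −78 to 0 °C; then 21 (1.0 equiv), −78 to 0 °C; 1 M HCl
Reagents that add atoms: none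
Why: γ-Acylation of a β-keto ester dianion with a Weinreb amide, in which the more reactive terminal carbanion is acylated and the amide prevents double addition; the new stereocentre at C4 is lost on enolisation in the next step.

Step 11
Reactants: 23 ethyl 4-methyl-3,5-dioxoheptanoate
Product: 24 6-ethyl-4-hydroxy-5-methyl-2H-pyran-2-one
Conditions: DBU (1.5 equiv), PhMe, 110 °C; then 1 M HCl
Reagents that add atoms: none
Why: Base-mediated enol lactonisation of a 3,5-diketo ester (the C5 enol oxygen attacks the ester carbonyl with loss of ethanol), the usual closure of 4-hydroxy-2-pyrones.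

Step 12
Reactants: 19 (2S)-2-methyl-1-[(3S)-3,5,7-trihydroxy-2,2-dimethylchroman-8-yl]butan-1-one; 24 6-ethyl-4-hydroxy-5-methyl-2H-pyran-2-one
Product: 27 6-ethyl-4-hydroxy-5-methyl-3-{[(3S)-3,5,7-trihydroxy-2,2-dimethyl-8-[(2S)-2-methylbutanoyl]chroman-6-yl]methyl}-2H-pyran-2-one (CNP0361212.1), via Mannich base 25 (not isolated), via ortho-quinone methide 26 (not isolated)
Conditions: [Me2N=CH2]I (1.05 equiv), MeCN, 25 °C; then 24 (1.5 equiv), 70 °C
Reagents that add atoms: N,N-dimethylmethyleneiminium iodide (Eschenmoser's salt), C=[N+](C)C.[I-]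
Why: Mannich aminomethylation of the only free, doubly activated ring position C6, then thermal loss of dimethylamine to an ortho-quinone methide that is captured at C3 of the 4-hydroxy-2-pyrone (Michael addition), the established way to join acylphloroglucinols and pyrones through a methylene bridge; pre-forming the Mannich base on 19 should suppress methylene-bridged homodimers, and no stereocentre is formed or touched.

**Compound list**

1 | 3,5-bis(benzyloxy)phenol | Oc1cc(OCc2ccccc2)cc(OCc2ccccc2)c1 | starting material
2 | 3,5-bis(benzyloxy)-2-bromophenol | Oc1cc(OCc2ccccc2)cc(OCc2ccccc2)c1Br | intermediate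
3 | [3,5-bis(benzyloxy)-2-bromophenoxy]trimethylsilane | C[Si](C)(C)Oc1cc(OCc2ccccc2)cc(OCc2ccccc2)c1Br | intermediate
4 | lithium 3,5-bis(benzyloxy)-2-(trimethylsilyl)phenoxide | [Li]Oc1cc(OCc2ccccc2)cc(OCc2ccccc2)c1[Si](C)(C)C | intermediate
5 | 3,5-bis(benzyloxy)-2-(trimethylsilyl)phenyl trifluoromethanesulfonate | C[Si](C)(C)c1c(OS(=O)(=O)C(F)(F)F)cc(OCc2ccccc2)cc1OCc1ccccc1 | intermediate
6 | 3-methylbut-2-enal | CC(C)=CC=O | starting material
7 | 3,5-bis(benzyloxy)benzyne (1,2-didehydro-3,5-bis(benzyloxy)benzene) | C1#CC(OCc2ccccc2)=CC(OCc2ccccc2)=C1 | intermediate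
8 | 3,5-bis(benzyloxy)-2-(2-methylprop-1-en-1-yl)-2H-benzo[b]oxete | CC(C)=CC1Oc2cc(OCc3ccccc3)cc(OCc3ccccc3)c21 | intermediate
9 | 3,5-bis(benzyloxy)-6-(3-methylbut-2-en-1-ylidene)cyclohexa-2,4-dien-1-one | CC(C)=CC=C1C(=O)C=C(OCc2ccccc2)C=C1OCc1ccccc1 | intermediate
10 | 5,7-bis(benzyloxy)-2,2-dimethyl-2H-chromene | CC1(C)C=Cc2c(OCc3ccccc3)cc(OCc3ccccc3)cc2O1 | intermediate
11 | (3S,4S)-5,7-bis(benzyloxy)-3,4-epoxy-2,2-dimethylchromane | CC1(C)Oc2cc(OCc3ccccc3)cc(OCc3ccccc3)c2[C@@H]2O[C@H]12 | intermediate
12 | (3S)-5,7-bis(benzyloxy)-2,2-dimethylchroman-3-ol | CC1(C)Oc2cc(OCc3ccccc3)cc(OCc3ccccc3)c2C[C@@H]1O | intermediate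
13 | (3S)-5,7-bis(benzyloxy)-8-bromo-2,2-dimethylchroman-3-ol | CC1(C)Oc2c(Br)c(OCc3ccccc3)cc(OCc3ccccc3)c2C[C@@H]1O | intermediate
14 | (S)-2-methylbutanoic acid | CC[C@H](C)C(=O)O | starting material
15 | (S)-1-(1H-imidazol-1-yl)-2-methylbutan-1-one | CC[C@H](C)C(=O)n1ccnc1 | intermediate
16 | (S)-N-methoxy-N,2-dimethylbutanamide | CC[C@H](C)C(=O)N(C)OC | intermediate
17 | lithium (3S)-5,7-bis(benzyloxy)-8-lithio-2,2-dimethylchroman-3-olate | CC1(C)Oc2c([Li])c(OCc3ccccc3)cc(OCc3ccccc3)c2C[C@@H]1O[Li] | intermediate
18 | (2S)-1-[(3S)-5,7-bis(benzyloxy)-3-hydroxy-2,2-dimethylchroman-8-yl]-2-methylbutan-1-one | CC[C@H](C)C(=O)c1c(OCc2ccccc2)cc(OCc2ccccc2)c2c1OC(C)(C)[C@@H](O)C2 | intermediate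
19 | (2S)-2-methyl-1-[(3S)-3,5,7-trihydroxy-2,2-dimethylchroman-8-yl]butan-1-one | CC[C@H](C)C(=O)c1c(O)cc(O)c2c1OC(C)(C)[C@@H](O)C2 | intermediate
20 | ethyl 3-oxopentanoate | CCC(=O)CC(=O)OCC | starting material
21 | N-methoxy-N-methylpropanamide | CCC(=O)N(C)OC | starting material
22 | dilithium dienolate of ethyl 3-oxopentanoate | CC([Li])C(O[Li])=CC(=O)OCC | intermediate
23 | ethyl 4-methyl-3,5-dioxoheptanoate | CCC(=O)C(C)C(=O)CC(=O)OCC | intermediate
24 | 6-ethyl-4-hydroxy-5-methyl-2H-pyran-2-one | CCc1oc(=O)cc(O)c1C | intermediate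
25 | (2S)-1-[(3S)-6-[(dimethylamino)methyl]-3,5,7-trihydroxy-2,2-dimethylchroman-8-yl]-2-methylbutan-1-one | CC[C@H](C)C(=O)c1c(O)c(CN(C)C)c(O)c2c1OC(C)(C)[C@@H](O)C2 | intermediate
26 | (3S)-3,7-dihydroxy-2,2-dimethyl-6-methylidene-8-[(2S)-2-methylbutanoyl]-3,4-dihydro-2H-chromen-5(6H)-one | CC[C@H](C)C(=O)C1=C(O)C(=C)C(=O)C2=C1OC(C)(C)[C@@H](O)C2 | intermediate
27 | 6-ethyl-4-hydroxy-5-methyl-3-{[(3S)-3,5,7-trihydroxy-2,2-dimethyl-8-[(2S)-2-methylbutanoyl]chroman-6-yl]methyl}-2H-pyran-2-one | CCc1oc(=O)c(Cc2c(O)c3c(c(C(=O)[C@@H](C)CC)c2O)OC(C)(C)[C@@H](O)C3)c(O)c1C | target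

**Step count and risks**

Total step count: 12. Longest linear sequence: 9 steps (steps 1, 2, 3, 4, 5, 6, 8, 9, 12).

Steps most likely to fail:

Step 3. The aryne may be consumed by an ene reaction with the allylic C–H bonds of 6, by [2+2] addition to its C=C bond, or by a second aryne adding to the ortho-quinone methide, so that the carbonyl pathway does not dominate. The fallback keeps the aryne and its regiochemistry but replaces the enal by a formamide, a better oxygen nucleophile without ene-active hydrogens. It sets out from 5: CsF in N,N-dimethylformamide (aryne insertion into the formamide C=O bond, hydrolytic work-up) should give 2,4-bis(benzyloxy)-6-hydroxybenzaldehyde F1. Addition of (2-methylprop-1-en-1-yl)magnesium bromide (2.5 equiv, THF, 0 °C) should give 3,5-bis(benzyloxy)-2-(1-hydroxy-3-methylbut-2-en-1-yl)phenol F2. Mild acid (pyridinium p-toluenesulfonate, PhMe, 80 °C) should dehydrate F2 through the same ortho-quinone methide 9 and oxa-6π closure, and the fallback comes back to the route at 10.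

Step 4 (felt in step 5). The 5,7-dialkoxy-substituted benzylic epoxide may ionise at C4 during oxidation, work-up or reduction; opening by adventitious nucleophiles or a 1,2-hydride shift to the chroman-3-one would lower the yield and erode the enantiomeric purity at C3. The fallback separates oxygenation from enantiocontrol and sets out from 10. Hydroboration–oxidation (BH3·THF; then NaOH, H2O2) should place the hydroxyl on C3 and give racemic 5,7-bis(benzyloxy)-2,2-dimethylchroman-3-ol F3. Dess–Martin oxidation should give 5,7-bis(benzyloxy)-2,2-dimethylchroman-3-one F4. Corey–Bakshi–Shibata reduction with the (R)-B-methyl oxazaborolidine derived from (R)-diphenylprolinol and BH3·SMe2, in which the fully substituted C2 acts as the large group, should give the (S)-alcohol, and the fallback comes back to the route at 12.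

Step 6. Bromination may be insufficiently site-selective between C8 and C6, or may go on to the dibromide, which would put the acyl group on the wrong ring carbon. The fallback fixes the acyl position before the pyran ring is closed and sets out from 2. Double lithiation (n-BuLi, 2.1 equiv, THF, −78 °C; O–H deprotonation, then bromine–lithium exchange) and acylation with 16 should give (2S)-1-[2,4-bis(benzyloxy)-6-hydroxyphenyl]-2-methylbutan-1-one F5, in which the acyl group sits next to the only free phenol. Condensation of F5 with 6 (ethylenediammonium diacetate, xylene, 140 °C; Knoevenagel-type condensation and oxa-6π electrocyclisation) can close the pyran ring only onto the ring carbon on the other side of that phenol and should give (2S)-1-[5,7-bis(benzyloxy)-2,2-dimethyl-2H-chromen-8-yl]-2-methylbutan-1-one F6. Jacobsen–Katsuki epoxidation under the conditions of step 4 should give (2S)-1-[(3S,4S)-5,7-bis(benzyloxy)-3,4-epoxy-2,2-dimethylchroman-8-yl]-2-methylbutan-1-one F7. Hydrogenolysis (H2, Pd/C, EtOAc) should cleave the benzylic C4–O bond and both benzyl ethers, and the fallback comes back to the route at 19.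

**Further compounds**

F1 | step 3 | 2,4-bis(benzyloxy)-6-hydroxybenzaldehyde | O=Cc1c(O)cc(OCc2ccccc2)cc1OCc1ccccc1
F2 | step 3 | 3,5-bis(benzyloxy)-2-(1-hydroxy-3-methylbut-2-en-1-yl)phenol | CC(C)=CC(O)c1c(O)cc(OCc2ccccc2)cc1OCc1ccccc1
F3 | step 4 | rac-5,7-bis(benzyloxy)-2,2-dimethylchroman-3-ol | CC1(C)Oc2cc(OCc3ccccc3)cc(OCc3ccccc3)c2CC1O
F4 | step 4 | 5,7-bis(benzyloxy)-2,2-dimethylchroman-3-one | CC1(C)Oc2cc(OCc3ccccc3)cc(OCc3ccccc3)c2CC1=O
F5 | step 6 | (2S)-1-[2,4-bis(benzyloxy)-6-hydroxyphenyl]-2-methylbutan-1-one | CC[C@H](C)C(=O)c1c(O)cc(OCc2ccccc2)cc1OCc1ccccc1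
F6 | step 6 | (2S)-1-[5,7-bis(benzyloxy)-2,2-dimethyl-2H-chromen-8-yl]-2-methylbutan-1-one | CC[C@H](C)C(=O)c1c(OCc2ccccc2)cc(OCc2ccccc2)c2C=CC(C)(C)Oc12
F7 | step 6 | (2S)-1-[(3S,4S)-5,7-bis(benzyloxy)-3,4-epoxy-2,2-dimethylchroman-8-yl]-2-methylbutan-1-one | CC[C@H](C)C(=O)c1c(OCc2ccccc2)cc(OCc2ccccc2)c2c1OC(C)(C)[C@H]1O[C@@H]21
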